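Atom labels C1–C15 follow germacrane numbering of the target (C12 lactone carbonyl, C13 exocyclic methylene, C14 methyl on C10, C15 hydroxymethyl on C4).

## Analysis of the target

- Target 42 is a germacranolide: a ten-membered carbocycle (C1–C10) fused across C6–C7 to an α-methylene-γ-butyrolactone (O–C6, C7, C11, C12, with exocyclic C11=C13).
- The carbocycle carries a trisubstituted 1,10-epoxide with C2 and C9 cis, a C4=C5 alkene with C3 and C6 cis and the free C15 hydroxymethyl on C4, an acetate at C3 and an angelate ((Z)-2-methylbut-2-enoate) at C8.
- There are six stereocentres, (1R,3S,6R,7R,8R,10S). C6, C7 and C8 are contiguous, with the lactone ring substituents at C6 and C7 trans. The epoxide pair C1/C10 must come from a Z alkene. C3 is separated from the others by the C4=C5 alkene and is 1,3-syn to the C1 oxygen.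
- Sensitive groups are the methylene lactone (Michael acceptor, reduced by borohydride), the angelate (isomerises to the tiglate under nucleophilic base), the epoxide (acid-labile, and β,γ to any carbonyl at C3), and the allylic acetate next to a free primary alcohol (acyl migration). A free C8 hydroxyl can also translactonise onto C12.
- The difficulty lies in a medium ring with two cis-configured elements, three differently treated oxygens, and stereocentres (C3, C1/C10) too remote from the lactone triad for reliable relay of chirality.
- The strategy rests on C7: it is bonded to C6, C8 and C11, and C11 carries C13. A butenolide C12(=O)–C11=C7–C6 is therefore electrophilic at C7 and, after addition, nucleophilic at C11, so a C8 nucleophile and a C13 electrophile can be attached in one flask while the C6 centre controls C7.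

## Retrosynthetic reasoning

**C15–O and C3–O (42 → 41 → 40).** The last operations are desilylation of 41 and acetylation of 40. The C15 oxygen is kept as the most robust silyl ether so that C3 can be acetylated alone, and it is freed last under buffered acidic conditions that do not move the acetate.

**C3 stereocentre (40 → 39 → 38).** The configuration at C3 is not expected to be set reliably during ring closure. Both epimers 38 are therefore oxidised to enone 39, and the C3–H bond is formed by Corey–Bakshi–Shibata reduction under catalyst control.

**C3–C4 ring bond (38 → 37).** The ring is opened at C3–C4, a Nozaki–Hiyama–Kishi closure between the C3 aldehyde and the C4 vinyl iodide of 37. This is the only ring bond that joins the two chain ends delivered by the key step (C2 and C5, each extended by one or two carbons). The vinyl iodide transfers its geometry with retention, which secures the cis relation of C3 and C6.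

**Epoxide (37 → 36 → 35).** The C1–O and C10–O bonds are removed to give Z alkene 35. The epoxide is made on the open chain by Shi epoxidation, and the C3 aldehyde is generated only afterwards (36 → 37). Direction by a C8 hydroxyl was ruled out: that hydroxyl has to be acylated early, since free it would lactolise with a C2 aldehyde, compete in the oxidations and translactonise. Epoxidation before the C2 homologation was also ruled out, because a 2,3-epoxy alcohol cannot be homologated cleanly to the β,γ-epoxy aldehyde.

**C11=C13 (35 → 33).** The methylene lactone is traced to Mannich base 33 by quaternisation and elimination via 34. The amine masks the acceptor through the hydride, ylide and borane steps. It is released immediately before the epoxidation, because a tertiary amine would be N-oxidised by the peroxide reagent.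

**C2–C3 (33 → 31 → 28 → 27).** C3 is cut off as the ylide carbon of 30 (from 29). Z-enal 28, from allylic alcohol 27, is methylenated to diene 31, and hydroboration of the terminal alkene gives 33. This homologation avoids cyanide, strong hydride or organometallic reagents that the lactone would not tolerate.

**C4=C5 and C15 (26 → 25 → 24 → 23 → 20).** The alkene is cut by a Wittig disconnection to aldehyde 22 (from alcohol 20) and ylide 21, which supplies C4 and C15. α-Iodination (24) places iodine on C4 cis to C6; reduction (25) and silylation (26) follow.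

**C8–O ester and C8–H (19 → 16 + 17; 16 → 15 → 14).** The angelate is attached from angelic acid 17 directly after C8 is set. The carbinol comes from ketone 15 by Corey–Bakshi–Shibata reduction, and 15 from hydrolysis of dithiane 14.

**C7–C8 and C11–C13 (14 → 10 + 2 + 11).** Both bonds are cut in one disconnection: dithiane 10 as the C8 acyl-anion equivalent, butenolide 2 as the C5–C6–C7–C11–C12 unit, and Eschenmoser's salt 11 as C13. Nothing else in the molecule allows two skeletal bonds and one stereocentre to be set from a single chiral-pool centre.

**C8–C9 and C1=C10 (10 → 8 + 7; 7 → 6 → 5 → 3 + 4).** Dithiane 10 comes from alkylation of 9 (from 8) with allylic bromide 7. The Z alkene is built by Still–Gennari olefination of 3 with 4, so that the two ends are different from the start (ester at C9, silyl ether at C2). Desymmetrising a Z-butenediol would require an unreliable differentiation of two similar allylic hydroxyls.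

**Protecting groups (2 → 1).** Butenolide 2 is the triethylsilyl ether of 1. The three silyl groups are graded so that they leave in the order C5 (triethylsilyl), C2 (tert-butyldimethylsilyl), C15 (tert-butyldiphenylsilyl).

## Alternatives that were turned down

**Alternative 1: double asymmetric hydrogenation and lactonisation.**
- Disconnection: C6 and C8 are traced back to two carbonyl carbons flanking C7 in an achiral, symmetric open chain whose C7 carries the C11–C12 ester arm.
- Forward key step: both carbonyls are hydrogenated under control of one chiral catalyst, and the diol ester lactonises through the C6 hydroxyl under equilibrating acid to the trans lactone A1.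
- For: C6, C7 and C8 arise in one catalytic operation from an achiral precursor. On this point it is stronger than the chosen route, which buys C6 from the chiral pool and needs a separate catalyst-controlled reduction (step 8) for C8.
- Against: A1 holds only C5–C9, C11 and C12. C13 is missing, and C5 and C9 are two similar primary chlorides next to oxygenated carbons, slow in substitution and in need of differentiation. All of C1–C4, C10 and C13–C15 still have to be attached in separate C–C bond formations.
- Comparison: the chosen key step delivers 14 with C8–C2 and C13 already attached and the Z alkene in place, so the carbon count after the key step is far higher for one extra reduction.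

**Alternative 2: anionic oxy-Cope ring expansion.**
- Disconnection: the C8–C9 bond of the ten-membered ring, with re-formation of a C1–C6 bond in a terpene-derived six-membered ring.
- Forward key step: an anionic oxy-Cope rearrangement opens the six-membered ring into the cyclodecadienone A2 (after protonation of the C6 enolate).
- For: the medium ring forms early, without high dilution and with a strong driving force. In ring formation it is clearly stronger than a late macrocyclisation such as step 22.
- Against: A2 has C2 and C9 trans on C1=C10, whereas the epoxide of the target needs them cis. C15 is a bare methyl that would need a late, poorly selective allylic oxidation. C11–C13 are absent and must be added at C7 with control of C6 and C7 on a flexible ring. The C8 silyl group must be oxidised to the alcohol in the presence of the alkenes.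
- Comparison: the chosen route fixes the Z geometry in 5 and brings the C15 oxygen in with 21, so all oxidation levels are in place before the ring is closed, at the price of a late ring closure.

**Alternative 3: sulfonium ylide closes ring and epoxide.**
- Disconnection: C1–C10 and O–C1 together.
- Forward key step: a C1 sulfonium ylide adds to the C10 methyl ketone, and the alkoxide displaces the sulfur group, giving the ring and the epoxide of A3 in one step.
- For: the endgame is shorter, and no β,γ-epoxy aldehyde is needed. That aldehyde is the weakest point of the chosen route (steps 21–22), so here the alternative is stronger.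
- Against: C1 and C10 and their cis relation are created during macrocyclisation without reagent control. The base needed for the ylide can enolise the methyl ketone. A3 carries C12 as an ether methylene, so a late allylic oxidation to the lactone is needed next to the epoxide.
- Comparison: the chosen route sets the epoxide on an open chain under catalyst control (step 20) and has the lactone oxidation level from compound 1 onwards. It accepts in exchange a separate ring closure and a redox correction at C3.

Key step: step 6

Assumption: 1, 3, 4, 8, 11, 17, 21 and 29, the D-fructose-derived Shi ketone and both antipodes of the 2-methyl-CBS-oxazaborolidine are taken to be purchasable.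

## Route

Step 1
Reactants: 1 (S)-5-(hydroxymethyl)furan-2(5H)-one
Product: 2 (S)-5-[(triethylsilyloxy)methyl]furan-2(5H)-one
Conditions: Et3SiCl, imidazole, CH2Cl2, 0 °C
Reagents that add atoms: chlorotriethylsilane, CC[Si](Cl)(CC)CC
Why: Standard silylation of a primary alcohol; the triethylsilyl group is chosen because it must later leave in the presence of the tert-butyldimethylsilyl ether at C2, and the C6 stereocentre is not touched.

Step 2
Reactants: 3 (tert-butyldimethylsilyloxy)acetaldehyde; 4 ethyl 2-[bis(2,2,2-trifluoroethoxy)phosphoryl]propanoate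
Product: 5 ethyl (Z)-4-(tert-butyldimethylsilyloxy)-2-methylbut-2-enoate
Conditions: KN(SiMe3)2, 18-crown-6, THF, −78 °C
Reagents that add atoms: none
Why: Still–Gennari olefination; the electron-poor phosphonate under dissociating conditions collapses kinetically to the Z-trisubstituted enoate, which places C9 and C2 cis on the future C1=C10 bond and leaves the two ends chemically different.

Step 3
Reactants: 5 ethyl (Z)-4-(tert-butyldimethylsilyloxy)-2-methylbut-2-enoate
Product: 6 (Z)-4-(tert-butyldimethylsilyloxy)-2-methylbut-2-en-1-ol
Conditions: i-Bu2AlH, CH2Cl2, −78 °C; aq. KNaC4H4O6 work-up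
Reagents that add atoms: none
Why: 1,2-Reduction of the enoate with i-Bu2AlH gives the allylic alcohol without affecting the alkene geometry or the silyl ether; the neutral tartrate work-up avoids silyl migration between the cis hydroxymethyl arms.

Step 4
Reactants: 6 (Z)-4-(tert-butyldimethylsilyloxy)-2-methylbut-2-en-1-ol
Product: 7 (Z)-1-bromo-4-(tert-butyldimethylsilyloxy)-2-methylbut-2-ene
Conditions: CBr4, PPh3, CH2Cl2, 0 °C
Reagents that add atoms: tetrabromomethane, BrC(Br)(Br)Br
Why: Appel bromination; bromide displaces the oxyphosphonium group at the primary carbon under neutral conditions, without allylic transposition or Z/E isomerisation.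

Step 5
Reactants: 8 1,3-dithiane; 7 (Z)-1-bromo-4-(tert-butyldimethylsilyloxy)-2-methylbut-2-ene
Product: 10 2-[(Z)-4-(tert-butyldimethylsilyloxy)-2-methylbut-2-en-1-yl]-1,3-dithiane, via 2-lithio-1,3-dithiane 9 (not isolated)
Conditions: n-BuLi, THF, −30 °C; then 7, −78 → −20 °C
Reagents that add atoms: none
Why: Corey–Seebach alkylation; the sulfur-stabilised carbanion displaces the primary allylic bromide directly (SN2), forming C8–C9 and installing C8 as a masked carbonyl.

Step 6
Reactants: 10 2-[(Z)-4-(tert-butyldimethylsilyloxy)-2-methylbut-2-en-1-yl]-1,3-dithiane; 2 (S)-5-[(triethylsilyloxy)methyl]furan-2(5H)-one; 11 Eschenmoser's salt (N,N-dimethylmethyleneiminium iodide)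
Product: 14 (3R,4S,5S)-3-[(dimethylamino)methyl]-4-{2-[(Z)-4-(tert-butyldimethylsilyloxy)-2-methylbut-2-en-1-yl]-1,3-dithian-2-yl}-5-[(triethylsilyloxy)methyl]dihydrofuran-2(3H)-one, via lithiated dithiane 12 (not isolated), via lactone lithium enolate 13 (not isolated)
Conditions: n-BuLi, THF, −30 °C; DMPU, −78 °C, add 2; then 11, −78 → 0 °C
Reagents that add atoms: none
Why: Deprotonation of 10 at the dithiane carbon gives carbanion 12, which adds in a Michael fashion to C7 of butenolide 2 to give lactone enolate 13, and the enolate is then aminomethylated at C11 by the iminium ion of 11 (Mannich reaction). The closest known reaction type is the tandem conjugate addition of 2-lithio-1,3-dithianes to 5-substituted butenolides with in situ trapping of the enolate by a carbon electrophile. No ring is closed; the step makes the two skeletal bonds C7–C8 and C11–C13. The new stereocentre C7 is controlled by the silyloxymethyl group on C6, which shields one face of the planar butenolide so that the bulky nucleophile enters anti to it. The C11 centre is controlled by the fully substituted dithiane carbon now on C7, the iminium ion approaching the enolate trans to it; this centre is removed later, so its control is not critical. The step needs 1,4- rather than 1,2-addition and addition rather than deprotonation of 2 at C6: the soft, delocalised dithiane anion, the polar co-solvent DMPU and the low temperature favour conjugate addition, and 2 is added to the preformed anion so that it never meets excess base. Both silyl ethers and the Z alkene are inert to the organolithium at −78 °C.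

Step 7
Reactants: 14 (3R,4S,5S)-3-[(dimethylamino)methyl]-4-{2-[(Z)-4-(tert-butyldimethylsilyloxy)-2-methylbut-2-en-1-yl]-1,3-dithian-2-yl}-5-[(triethylsilyloxy)methyl]dihydrofuran-2(3H)-one
Product: 15 (3R,4S,5S)-4-[(Z)-5-(tert-butyldimethylsilyloxy)-3-methylpent-3-enoyl]-3-[(dimethylamino)methyl]-5-[(triethylsilyloxy)methyl]dihydrofuran-2(3H)-one (C8 ketone)
Conditions: HgCl2, CaCO3, MeCN/H2O (4:1), rt
Reagents that add atoms: water, O
Why: Thiophilic HgCl2 hydrolyses the dithioacetal under carbonate-buffered, nearly neutral conditions that spare the silyl ethers, the alkene and the amine. Neutrality also suppresses β-elimination of the lactone oxygen from the new β-acyloxy ketone, which is reduced without delay.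

Step 8
Reactants: 15 C8 ketone
Product: 16 (3R,4R,5S)-4-[(1R,3Z)-5-(tert-butyldimethylsilyloxy)-1-hydroxy-3-methylpent-3-en-1-yl]-3-[(dimethylamino)methyl]-5-[(triethylsilyloxy)methyl]dihydrofuran-2(3H)-one ((8R)-alcohol)
Conditions: (S)-2-methyl-CBS-oxazaborolidine, catecholborane, toluene, −78 °C; MeOH, then pH 9 buffer
Reagents that add atoms: none
Why: Corey–Bakshi–Shibata reduction; the catalyst binds the ketone with the α-branched C7 side as the large and the C9 methylene as the small substituent, so the (S)-catalyst should deliver hydride to give the (8R)-alcohol under reagent control. Catecholborane is used because its adduct with the dimethylamino group is cleaved on work-up.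

Step 9
Reactants: 16 (8R)-alcohol; 17 angelic acid ((Z)-2-methylbut-2-enoic acid)
Product: 19 C8 angelate of 16 (lactone 3R,4R,5S; C8 R; all other groups unchanged), via angelic 2,4,6-trichlorobenzoic anhydride 18 (not isolated)
Conditions: 17, 2,4,6-trichlorobenzoyl chloride, Et3N, toluene, rt; then 16, 80 °C
Reagents that add atoms: none
Why: Yamaguchi-type acylation through the mixed anhydride without a nucleophilic catalyst transfers the angeloyl group with its Z geometry intact. Acylating now blocks the C8 hydroxyl against translactonisation onto C12 and against the later oxidations.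

Step 10
Reactants: 19 C8 angelate
Product: 20 primary alcohol at C5 (19 with the triethylsilyl ether cleaved)
Conditions: AcOH/THF/H2O (3:1:1), rt
Reagents that add atoms: none
Why: Acid-catalysed solvolysis removes the primary triethylsilyl ether much faster than the tert-butyldimethylsilyl ether at C2; the amine is protonated and inert under these conditions.

Step 11
Reactants: 20 C5 alcohol; 21 (triphenylphosphoranylidene)acetaldehyde
Product: 23 (E)-enal (lactone C5 now bears CH=CH–CHO, that is C5=C4 and the C15 aldehyde), via C5 aldehyde 22 (not isolated)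
Conditions: Dess–Martin periodinane, NaHCO3, CH2Cl2, 0 °C → rt; then 21, 40 °C
Reagents that add atoms: none
Why: Dess–Martin oxidation gives the configurationally labile α-acyloxy aldehyde, which is trapped in the same flask by the stabilised ylide (Wittig reaction) to give the E-enal. This adds C4 and C15 at the correct oxidation level.

Step 12
Reactants: 23 (E)-enal
Product: 24 (Z)-2-iodoenal (iodine on C4, cis to C6)
Conditions: I2, pyridine, DMAP (cat.), CH2Cl2, rt, dark
Reagents that add atoms: iodine, II
Why: α-Iodination of an enal by conjugate addition of the pyridine base at C5, iodination of the enolate at C4 and elimination. The more stable (Z)-2-iodoenal should form, with iodine cis to C6 and the formyl group trans, which is the geometry required for the ring alkene.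

Step 13
Reactants: 24 (Z)-2-iodoenal
Product: 25 (Z)-2-iodoallylic alcohol (C15 hydroxymethyl)
Conditions: NaBH4, CeCl3·7H2O, MeOH, −40 °C
Reagents that add atoms: none
Why: Luche reduction; the cerium-modified borohydride reduces the aldehyde 1,2 at low temperature and leaves lactone, esters, vinyl iodide and the amine-masked acceptor untouched.

Step 14
Reactants: 25 (Z)-2-iodoallylic alcohol
Product: 26 C15 tert-butyldiphenylsilyl ether of 25
Conditions: t-BuPh2SiCl, imidazole, CH2Cl2, rt
Reagents that add atoms: tert-butyl(chloro)diphenylsilane, CC(C)(C)[Si](Cl)(c1ccccc1)c1ccccc1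
Why: Silylation of the primary allylic alcohol; this is the most robust of the three silyl groups and is meant to survive to the last step.

Step 15
Reactants: 26 C15 silyl ether
Product: 27 primary Z-allylic alcohol at C2 (26 with the tert-butyldimethylsilyl ether cleaved)
Conditions: HF·pyridine, pyridine, THF, 0 °C
Reagents that add atoms: none
Why: Buffered HF·pyridine cleaves the primary tert-butyldimethylsilyl ether selectively in the presence of the bulkier tert-butyldiphenylsilyl ether.

Step 16
Reactants: 27 C2 allylic alcohol
Product: 28 (Z)-enal (C2 aldehyde conjugated with C1=C10)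
Conditions: MnO2, CH2Cl2, rt
Reagents that add atoms: none
Why: MnO2 oxidises allylic alcohols selectively under neutral heterogeneous conditions, which should preserve the Z geometry and leave the amine and the vinyl iodide alone.

Step 17
Reactants: 28 (Z)-enal; 29 methyltriphenylphosphonium bromide
Product: 31 (Z)-1,3-diene (terminal C2=C3 vinyl group on the Z C1=C10 alkene), via methylenetriphenylphosphorane 30 (not isolated)
Conditions: 29, KN(SiMe3)2, THF, 0 °C; then 28, −78 → 0 °C
Reagents that add atoms: none
Why: Wittig methylenation; the non-stabilised ylide reacts with the aldehyde at low temperature far faster than with the lactone or the esters and supplies C3. No excess base is present, so the Z-enal is not isomerised through its dienolate.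

Step 18
Reactants: 31 (Z)-1,3-diene
Product: 33 homoallylic alcohol (primary hydroxyl on C3, Z C1=C10 alkene retained), via B-alkyl-9-borabicyclononane 32 (not isolated)
Conditions: 9-BBN, THF, 0 °C → rt; then H2O2, aq. NaOAc, 0 °C
Reagents that add atoms: hydrogen peroxide, OO
Why: Hydroboration–oxidation; 9-BBN adds to the monosubstituted terminal alkene of the diene with boron on C3 and ignores the trisubstituted alkenes, the angelate and the vinyl iodide, and buffered peroxide replaces boron by hydroxyl. Any amine N-oxide formed in the work-up eliminates to the same methylene lactone that step 19 produces.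

Step 19
Reactants: 33 homoallylic alcohol
Product: 35 α-methylene lactone (C11=C13; lactone 4R,5S), via trimethylammonium iodide 34 (not isolated)
Conditions: MeI, MeCN, rt; then aq. NaHCO3, rt
Reagents that add atoms: none
Why: Exhaustive methylation gives the quaternary salt, which undergoes E1cB (Hofmann-type) elimination of trimethylamine with mild base to unveil the methylene lactone. It is done here because the tertiary amine would be N-oxidised in the next step.

Step 20
Reactants: 35 α-methylene lactone
Product: 36 (1R,10S)-cis-epoxy alcohol (epoxide at C1–C10, free C3 hydroxyl)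
Conditions: D-fructose-derived Shi ketone (0.3 equiv), KHSO5 (as 2KHSO5·KHSO4·K2SO4), K2CO3, Bu4NHSO4, MeCN/CH2(OMe)2, aq. Na2B4O7 buffer (pH 10.5), 0 °C
Reagents that add atoms: potassium peroxymonosulfate, [K+].[O-]S(=O)(=O)OO
Why: Shi epoxidation; the chiral dioxirane attacks only the electron-rich trisubstituted C1=C10 alkene, not the angelate, the methylene lactone or the iodoalkene. In the spiro transition state the single vinylic hydrogen (on C1) lies next to the ketal of the catalyst, which for the D-fructose-derived ketone should give the (1R,10S)-epoxide (reagent control). The Z geometry is transferred as the cis epoxide.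

Step 21
Reactants: 36 epoxy alcohol
Product: 37 β,γ-epoxy aldehyde (C3 aldehyde)
Conditions: Dess–Martin periodinane, NaHCO3, CH2Cl2, 0 °C; used at once
Reagents that add atoms: none
Why: Buffered Dess–Martin oxidation gives the aldehyde under non-basic conditions; it is not stored because enolisation toward C2 would open the epoxide.

Step 22
Reactants: 37 β,γ-epoxy aldehyde
Product: 38 macrocyclic allylic alcohol as both C3 epimers (ten-membered ring closed; C15 silyl ether, C8 angelate, 1,10-epoxide, methylene lactone)
Conditions: CrCl2 (10 equiv), NiCl2 (cat.), degassed DMSO, rt, 0.002 M, slow addition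
Reagents that add atoms: none
Why: Nozaki–Hiyama–Kishi reaction; nickel-catalysed formation of the alkenylchromium species from the vinyl iodide with retention of geometry, followed by its chemoselective 1,2-addition to the aldehyde, closes the ring at C3–C4 under neutral conditions. High dilution favours cyclisation, and the configuration at C3 is not relied upon.

Step 23
Reactants: 38 macrocyclic allylic alcohol (C3 epimers)
Product: 39 macrocyclic enone (C3 ketone conjugated with C4=C5)
Conditions: Dess–Martin periodinane, NaHCO3, CH2Cl2, 0 °C
Reagents that add atoms: none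
Why: Oxidation of the allylic alcohol converges both C3 epimers on one enone under buffered, non-basic conditions that keep the β,γ-epoxide closed.

Step 24
Reactants: 39 macrocyclic enone
Product: 40 (3S)-allylic alcohol
Conditions: (R)-2-methyl-CBS-oxazaborolidine, catecholborane, toluene, −78 °C
Reagents that add atoms: none
Why: Corey–Bakshi–Shibata reduction of an α-substituted enone, with the alkenyl carbon C4 as the large and the C2 methylene as the small substituent, so the (R)-catalyst should give the (3S)-alcohol. 1,2-Reduction at low temperature leaves the methylene lactone, the angelate and the epoxide untouched.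

Step 25
Reactants: 40 (3S)-allylic alcohol
Product: 41 C3 acetate
Conditions: Ac2O, pyridine, DMAP (cat.), CH2Cl2, 0 °C
Reagents that add atoms: acetic anhydride, CC(=O)OC(C)=O
Why: Acylation of the secondary allylic alcohol under mild base with retention at C3; the only other oxygen that could react (O15) is still silylated.

Step 26
Reactants: 41 C3 acetate
Product: 42 target (1R,3S,6R,7R,8R,10S)
Conditions: HF·pyridine, pyridine, THF, 0 °C → rt
Reagents that add atoms: none
Why: Fluoride-induced cleavage of the tert-butyldiphenylsilyl ether under buffered, slightly acidic conditions, which avoid base-promoted acetyl migration from O3 to O15 and isomerisation of the angelate and are mild enough for the trisubstituted epoxide.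

## Compound list

1 | (S)-5-(hydroxymethyl)furan-2(5H)-one | O=C1C=C[C@@H](CO)O1 | starting material
2 | (S)-5-[(triethylsilyloxy)methyl]furan-2(5H)-one | O=C1C=C[C@@H](CO[Si](CC)(CC)CC)O1 | intermediate
3 | (tert-butyldimethylsilyloxy)acetaldehyde | O=CCO[Si](C)(C)C(C)(C)C | starting material
4 | ethyl 2-[bis(2,2,2-trifluoroethoxy)phosphoryl]propanoate | CCOC(=O)C(C)P(=O)(OCC(F)(F)F)OCC(F)(F)F | starting material
5 | ethyl (Z)-4-(tert-butyldimethylsilyloxy)-2-methylbut-2-enoate | CCOC(=O)/C(C)=C\CO[Si](C)(C)C(C)(C)C | intermediate
6 | (Z)-4-(tert-butyldimethylsilyloxy)-2-methylbut-2-en-1-ol | OC/C(C)=C\CO[Si](C)(C)C(C)(C)C | intermediate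
7 | (Z)-1-bromo-4-(tert-butyldimethylsilyloxy)-2-methylbut-2-ene | BrC/C(C)=C\CO[Si](C)(C)C(C)(C)C | intermediate
8 | 1,3-dithiane | C1CSCSC1 | starting material
9 | 2-lithio-1,3-dithiane | [Li]C1SCCCS1 | intermediate (not isolated)
10 | 2-[(Z)-4-(tert-butyldimethylsilyloxy)-2-methylbut-2-en-1-yl]-1,3-dithiane | C1CSC(C/C(C)=C\CO[Si](C)(C)C(C)(C)C)SC1 | intermediate
11 | Eschenmoser's salt (N,N-dimethylmethyleneiminium iodide) | C=[N+](C)C.[I-] | starting material
12 | 2-lithio derivative of 10 | [Li]C1(C/C(C)=C\CO[Si](C)(C)C(C)(C)C)SCCCS1 | intermediate (not isolated)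
13 | lithium enolate of the conjugate adduct (C7 dithianyl, C6 silyloxymethyl trans) | [Li]OC1=C[C@@H]([C@@H](CO[Si](CC)(CC)CC)O1)C1(C/C(C)=C\CO[Si](C)(C)C(C)(C)C)SCCCS1 | intermediate (not isolated)
14 | (3R,4S,5S)-3-[(dimethylamino)methyl]-4-{2-[(Z)-4-(tert-butyldimethylsilyloxy)-2-methylbut-2-en-1-yl]-1,3-dithian-2-yl}-5-[(triethylsilyloxy)methyl]dihydrofuran-2(3H)-one | CN(C)C[C@@H]1C(=O)O[C@H](CO[Si](CC)(CC)CC)[C@H]1C2(C/C(C)=C\CO[Si](C)(C)C(C)(C)C)SCCCS2 | intermediate
15 | (3R,4S,5S)-4-[(Z)-5-(tert-butyldimethylsilyloxy)-3-methylpent-3-enoyl]-3-[(dimethylamino)methyl]-5-[(triethylsilyloxy)methyl]dihydrofuran-2(3H)-one | CN(C)C[C@@H]1C(=O)O[C@H](CO[Si](CC)(CC)CC)[C@H]1C(=O)C/C(C)=C\CO[Si](C)(C)C(C)(C)C | intermediate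
16 | (3R,4R,5S)-4-[(1R,3Z)-5-(tert-butyldimethylsilyloxy)-1-hydroxy-3-methylpent-3-en-1-yl]-3-[(dimethylamino)methyl]-5-[(triethylsilyloxy)methyl]dihydrofuran-2(3H)-one | CN(C)C[C@@H]1C(=O)O[C@H](CO[Si](CC)(CC)CC)[C@H]1[C@H](O)C/C(C)=C\CO[Si](C)(C)C(C)(C)C | intermediate
17 | angelic acid, (Z)-2-methylbut-2-enoic acid | C/C=C(/C)C(=O)O | starting material
18 | angelic 2,4,6-trichlorobenzoic anhydride | C/C=C(/C)C(=O)OC(=O)c1c(Cl)cc(Cl)cc1Cl | intermediate (not isolated)
19 | C8 angelate of 16 (lactone 3R,4R,5S; C8 R) | CN(C)C[C@@H]1C(=O)O[C@H](CO[Si](CC)(CC)CC)[C@H]1[C@H](OC(=O)/C(C)=C\C)C/C(C)=C\CO[Si](C)(C)C(C)(C)C | intermediate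
20 | 19 with the triethylsilyl ether cleaved (primary alcohol at C5) | CN(C)C[C@@H]1C(=O)O[C@H](CO)[C@H]1[C@H](OC(=O)/C(C)=C\C)C/C(C)=C\CO[Si](C)(C)C(C)(C)C | intermediate
21 | (triphenylphosphoranylidene)acetaldehyde | O=CC=P(c1ccccc1)(c1ccccc1)c1ccccc1 | starting material
22 | C5 aldehyde from 20 (formyl group on lactone C5) | CN(C)C[C@@H]1C(=O)O[C@H](C=O)[C@H]1[C@H](OC(=O)/C(C)=C\C)C/C(C)=C\CO[Si](C)(C)C(C)(C)C | intermediate (not isolated)
23 | (E)-enal: lactone C5 bears (E)-CH=CH–CHO (C5=C4, C15 aldehyde) | CN(C)C[C@@H]1C(=O)O[C@H](/C=C/C=O)[C@H]1[C@H](OC(=O)/C(C)=C\C)C/C(C)=C\CO[Si](C)(C)C(C)(C)C | intermediate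
24 | (Z)-2-iodoenal: 23 with iodine on C4, cis to C6 | CN(C)C[C@@H]1C(=O)O[C@H](/C=C(/C=O)I)[C@H]1[C@H](OC(=O)/C(C)=C\C)C/C(C)=C\CO[Si](C)(C)C(C)(C)C | intermediate
25 | (Z)-2-iodoallylic alcohol: 24 with the C15 aldehyde reduced to CH2OH | CN(C)C[C@@H]1C(=O)O[C@H](/C=C(/CO)I)[C@H]1[C@H](OC(=O)/C(C)=C\C)C/C(C)=C\CO[Si](C)(C)C(C)(C)C | intermediate
26 | C15 tert-butyldiphenylsilyl ether of 25 | CN(C)C[C@@H]1C(=O)O[C@H](/C=C(/CO[Si](c2ccccc2)(c2ccccc2)C(C)(C)C)I)[C@H]1[C@H](OC(=O)/C(C)=C\C)C/C(C)=C\CO[Si](C)(C)C(C)(C)C | intermediate
27 | 26 with the tert-butyldimethylsilyl ether cleaved (primary Z-allylic alcohol at C2) | CN(C)C[C@@H]1C(=O)O[C@H](/C=C(/CO[Si](c2ccccc2)(c2ccccc2)C(C)(C)C)I)[C@H]1[C@H](OC(=O)/C(C)=C\C)C/C(C)=C\CO | intermediate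
28 | (Z)-enal: 27 oxidised at C2 | CN(C)C[C@@H]1C(=O)O[C@H](/C=C(/CO[Si](c2ccccc2)(c2ccccc2)C(C)(C)C)I)[C@H]1[C@H](OC(=O)/C(C)=C\C)C/C(C)=C\C=O | intermediate
29 | methyltriphenylphosphonium bromide | C[P+](c1ccccc1)(c1ccccc1)c1ccccc1.[Br-] | starting material
30 | methylenetriphenylphosphorane | C=P(c1ccccc1)(c1ccccc1)c1ccccc1 | intermediate (not isolated)
31 | (Z)-1,3-diene: 28 methylenated (C2=C3 vinyl on the Z C1=C10 alkene) | CN(C)C[C@@H]1C(=O)O[C@H](/C=C(/CO[Si](c2ccccc2)(c2ccccc2)C(C)(C)C)I)[C@H]1[C@H](OC(=O)/C(C)=C\C)C/C(C)=C\C=C | intermediate
32 | B-alkyl-9-borabicyclo[3.3.1]nonane from 31 (boron on C3) | CN(C)C[C@@H]1C(=O)O[C@H](/C=C(/CO[Si](c2ccccc2)(c2ccccc2)C(C)(C)C)I)[C@H]1[C@H](OC(=O)/C(C)=C\C)C/C(C)=C\CCB1C2CCCC1CCC2 | intermediate (not isolated)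
33 | homoallylic alcohol: primary hydroxyl on C3, Z C1=C10 alkene | CN(C)C[C@@H]1C(=O)O[C@H](/C=C(/CO[Si](c2ccccc2)(c2ccccc2)C(C)(C)C)I)[C@H]1[C@H](OC(=O)/C(C)=C\C)C/C(C)=C\CCO | intermediate
34 | trimethylammonium iodide of 33 | C[N+](C)(C)C[C@@H]1C(=O)O[C@H](/C=C(/CO[Si](c2ccccc2)(c2ccccc2)C(C)(C)C)I)[C@H]1[C@H](OC(=O)/C(C)=C\C)C/C(C)=C\CCO.[I-] | intermediate (not isolated)
35 | α-methylene lactone (C11=C13; lactone 4R,5S; C8 R) with the C3 alcohol and the Z C1=C10 alkene | C=C1C(=O)O[C@H](/C=C(/CO[Si](c2ccccc2)(c2ccccc2)C(C)(C)C)I)[C@H]1[C@H](OC(=O)/C(C)=C\C)C/C(C)=C\CCO | intermediate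
36 | (1R,10S)-cis-epoxide of 35 | C=C1C(=O)O[C@H](/C=C(/CO[Si](c2ccccc2)(c2ccccc2)C(C)(C)C)I)[C@H]1[C@H](OC(=O)/C(C)=C\C)C[C@]2(C)O[C@@H]2CCO | intermediate
37 | β,γ-epoxy aldehyde: 36 oxidised at C3 | C=C1C(=O)O[C@H](/C=C(/CO[Si](c2ccccc2)(c2ccccc2)C(C)(C)C)I)[C@H]1[C@H](OC(=O)/C(C)=C\C)C[C@]2(C)O[C@@H]2CC=O | intermediate
38 | macrocyclic allylic alcohol, both C3 epimers (1R,6R,7R,8R,10S): germacranolide with C15 tert-butyldiphenylsilyl ether, C8 angelate, 1,10-epoxide, free C3 hydroxyl | C=C1C(=O)O[C@@H]2/C=C(/CO[Si](c3ccccc3)(c3ccccc3)C(C)(C)C)C(O)C[C@H]3O[C@@]3(C)C[C@@H](OC(=O)/C(C)=C\C)[C@@H]12 | intermediate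
39 | macrocyclic enone (C3 ketone) | C=C1C(=O)O[C@@H]2/C=C(/CO[Si](c3ccccc3)(c3ccccc3)C(C)(C)C)C(=O)C[C@H]3O[C@@]3(C)C[C@@H](OC(=O)/C(C)=C\C)[C@@H]12 | intermediate
40 | (3S)-allylic alcohol (1R,3S,6R,7R,8R,10S) | C=C1C(=O)O[C@@H]2/C=C(/CO[Si](c3ccccc3)(c3ccccc3)C(C)(C)C)[C@@H](O)C[C@H]3O[C@@]3(C)C[C@@H](OC(=O)/C(C)=C\C)[C@@H]12 | intermediate
41 | C3 acetate of 40 | C=C1C(=O)O[C@@H]2/C=C(/CO[Si](c3ccccc3)(c3ccccc3)C(C)(C)C)[C@@H](OC(C)=O)C[C@H]3O[C@@]3(C)C[C@@H](OC(=O)/C(C)=C\C)[C@@H]12 | intermediate
42 | target: (1R,3S,6R,7R,8R,10S)-3-acetoxy-8-angeloyloxy-1,10-epoxy-15-hydroxygermacra-4(Z),11(13)-dien-6,12-olide | C=C1C(=O)O[C@@H]2/C=C(/CO)[C@@H](OC(C)=O)C[C@H]3O[C@@]3(C)C[C@@H](OC(=O)/C(C)=C\C)[C@@H]12 | target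

## Step count and least certain steps

Total step count: 26. Longest linear sequence: 25 steps (3 → 42, steps 2–26); the butenolide branch contributes one step (step 1).

**Step 6 (key step).** The most likely failure is proton transfer from C6 of butenolide 2 to the basic carbanion 12, or 1,2-addition to the lactone carbonyl, either of which lowers the amount of conjugate adduct. Incomplete capture of enolate 13 by the poorly soluble iminium salt is the second risk. Fallback: starting from 10 and 2, the conjugate addition is run alone and quenched with a proton source to give the trans lactone (4S,5S)-4-{2-[(Z)-4-(tert-butyldimethylsilyloxy)-2-methylbut-2-en-1-yl]-1,3-dithian-2-yl}-5-[(triethylsilyloxy)methyl]dihydrofuran-2(3H)-one F1. F1 is then enolised separately with LiN(iPr)2 at −78 °C and aminomethylated with 11, which returns to 14.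

**Step 22.** The β,γ-epoxy aldehyde 37 can open its epoxide by enolisation toward C2 under the Lewis-acidic chromium salts, and intermolecular coupling or simple reduction of the C–I bond can compete with closure of the strained ten-membered ring. Fallback: starting from 35, the alcohol is oxidised to the β,γ-unsaturated aldehyde F3 and the ring is closed by the same CrCl2/NiCl2 coupling to the macrocyclic dienol F4 (both C3 epimers). The C1=C10 bond of F4 is then epoxidised with the Shi ketone, which returns to 38; the epoxide is thus introduced only after the aldehyde has been consumed.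

**Step 20.** Face selectivity may be lower than for E-trisubstituted alkenes because the C9 methylene, not a methyl group, occupies the position next to the catalyst. The basic aqueous medium may also attack the methylene lactone. Fallback: starting from 35, the C3 hydroxyl is used as a directing group in a vanadium-catalysed epoxidation with VO(OiPr)3, a C2-symmetric chiral bishydroxamic acid ligand (the antipode that delivers oxygen to the (1R,10S) face) and cumene hydroperoxide under neutral conditions, which returns to 36 (no new compound, F0).

**Step 8.** The dimethylamino group can bind the borane and the catalyst, and the resident stereocentres at C7 and C11 may oppose the catalyst, so that facial selectivity at C8 erodes; slow reduction would also give the β-acyloxy ketone time to eliminate. Fallback: starting from 15, reduction with NaBH4/CeCl3·7H2O is used and, if the (8S)-alcohol F2 predominates, it is esterified with 17 under Mitsunobu conditions (PPh3, diisopropyl azodicarboxylate), which inverts C8 and returns directly to 19.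

**Step 24.** The conformation of the ten-membered enone may override the catalyst, so that hydride is delivered to the wrong face of C3. Fallback: starting from 39, if the (3R)-alcohol F5 is obtained (with either catalyst antipode or with a simple 1,2-selective hydride), it is converted with acetic acid under Mitsunobu conditions, with inversion at C3, into 41.

## Further compounds

F1 | step 6 | (4S,5S)-4-{2-[(Z)-4-(tert-butyldimethylsilyloxy)-2-methylbut-2-en-1-yl]-1,3-dithian-2-yl}-5-[(triethylsilyloxy)methyl]dihydrofuran-2(3H)-one | O=C1C[C@@H]([C@@H](CO[Si](CC)(CC)CC)O1)C1(C/C(C)=C\CO[Si](C)(C)C(C)(C)C)SCCCS1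
F2 | step 8 | (8S)-epimer of 16 | CN(C)C[C@@H]1C(=O)O[C@H](CO[Si](CC)(CC)CC)[C@H]1[C@@H](O)C/C(C)=C\CO[Si](C)(C)C(C)(C)C
F0 | step 20 | none | none
F3 | step 22 | β,γ-unsaturated aldehyde from 35 (C3 aldehyde, Z C1=C10 alkene) | C=C1C(=O)O[C@H](/C=C(/CO[Si](c2ccccc2)(c2ccccc2)C(C)(C)C)I)[C@H]1[C@H](OC(=O)/C(C)=C\C)C/C(C)=C\CC=O
F4 | step 22 | macrocyclic dienol, both C3 epimers (Z C1=C10 alkene, no epoxide) | C=C1C(=O)O[C@@H]2/C=C(/CO[Si](c3ccccc3)(c3ccccc3)C(C)(C)C)C(O)C/C=C(C)\C[C@@H](OC(=O)/C(C)=C\C)[C@@H]12
F5 | step 24 | (3R)-epimer of 40 | C=C1C(=O)O[C@@H]2/C=C(/CO[Si](c3ccccc3)(c3ccccc3)C(C)(C)C)[C@H](O)C[C@H]3O[C@@]3(C)C[C@@H](OC(=O)/C(C)=C\C)[C@@H]12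
A1 | alternative 1 | trans-5-(chloromethyl)-4-(2-chloro-1-hydroxyethyl)dihydrofuran-2(3H)-one | O=C1C[C@H]([C@H](O)CCl)[C@@H](CCl)O1
A2 | alternative 2 | 3-(tert-butyldimethylsilyloxy)-8-(dimethylphenylsilyl)-4,10-dimethylcyclodeca-1(10),4-dien-6-one | O=C1/C=C(/C)[C@@H](O[Si](C)(C)C(C)(C)C)C/C=C(\C)/C[C@@H]([Si](C)(C)c2ccccc2)C1
A3 | alternative 3 | tricyclic 1,10-epoxide with the methylene tetrahydrofuran (C3 4-methoxybenzyl ether, C8 tert-butyldimethylsilyl ether, C15 tert-butyldiphenylsilyl ether) | C=C1CO[C@@H]2/C=C(/CO[Si](c3ccccc3)(c3ccccc3)C(C)(C)C)[C@@H](OCc3ccc(OC)cc3)C[C@H]3O[C@@]3(C)C[C@@H](O[Si](C)(C)C(C)(C)C)[C@@H]12
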